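## The problem

Target 15 is the isofraxidin (7-hydroxy-6,8-dimethoxycoumarin) ether of a C15 bicyclic alcohol. Drimane numbering is used throughout: ring A is C1–C2–C3–C4–C5–C10 with the enone C1=C2–C3=O and two methyls on C4; ring B is C5–C6–C7–C8–C9–C10 with an exocyclic methylene C8=C12; C9 carries the C11H2–OAr arm and C10 the angular methyl.

- The two rings are trans-fused across C5–C10, and C10 is quaternary, so it has to be created in a C–C bond-forming event with absolute control.
- The three stereocentres are contiguous (5S,9S,10R). C5 can be slaved to C10 if both arise from one alkene of defined geometry. C9 carries its arm on the face opposite the angular methyl (axial), which is the face a reagent would choose on a C8=C9 alkene, so C10 can control C9.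
- C4 is quaternary and flanked by the ketone. Once C1=C2 is in place it is the only carbon α to the carbonyl that bears hydrogens, so both methyls can be introduced by enolate chemistry.
- The coumarin lactone is opened by bases and nucleophiles and is a Michael acceptor. The exocyclic alkene migrates into the ring under acid, and the C11 arm sits on a hindered, β-branched carbon. The arene should therefore arrive last and under neutral conditions.
- The enabling feature is ring A itself: a cyclohex-2-enone whose C1=C2–C3(=O)–C4 unit maps onto a 1-methoxy-3-siloxybutadiene. Its C5–C10 bond maps onto the C=C bond of an α-methyl enal whose formyl carbon is C9. That formyl group is also the handle for closing ring B.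

## Retrosynthesis

**C11–O bond.** Cutting the aryl ether of 15 gives the primary alcohol 13, (hydroxymethyl)drimadienone, and isofraxidin 14. This cut comes first because 14 is purchasable and its lactone would not survive the enolate, nickel and indium chemistry needed for the terpene. Alcohol 13 holds all three stereocentres and no arene. The forward reaction must form an ether at a β-branched primary carbon without base, which points to a Mitsunobu reaction.

**C9–C11 bond.** Cutting this bond in 13 leaves an allyl nucleophile spread over C9–C8–C12 and formaldehyde, and leads to the allylic bromide 12. The alternative of methylenating a C8 ketone would place an epimerisable C9 next to a carbonyl. The chosen cut makes the exocyclic alkene and the C9 centre in one event and lets the angular methyl choose the face. Bromide 12 has one stereocentre fewer. The forward step must be γ-selective and must prefer formaldehyde over the C3 ketone.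

**Allylic transposition and protecting group.** Bromide 12 comes from the 2-methylidene alcohol 11 by bromination with allylic shift, and 11 from its triethylsilyl ether 10. No skeletal bond is cut. The value of this step is that 11 and 10 have the substitution pattern produced by a reductive alkyne–aldehyde coupling.

**C4–CH3 bonds.** Removing both methyls from 10 gives the silyl ether 8. The methyls are cut here because a diene carrying them at its terminus would be a poor cycloaddition partner, whereas in 8 the C4 position is the only enolisable one. The forward double alkylation must come after the aldehyde is consumed and before a free hydroxyl or the coumarin is present.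

**C8–C9 bond.** Opening ring B of 8 at this bond gives the ynal 7, in which C6–C7–C8–C12 is a but-3-ynyl chain on C5 and C9 is a formyl group on C10. Cuts at C5–C6 or C9–C10 would break bonds to stereocentres. This one touches none and uses the aldehyde that the cycloaddition needs anyway. The forward reaction is a nickel-catalysed reductive cyclisation with a silane, which must leave the enone alone.

**C1–C10 and C4–C5 bonds (key step).** Ring A of 7 is cut into Danishefsky's diene 5 and the E-enal 4, with the silyl enol ether cycloadduct 6 as the intermediate. One ring, two skeletal bonds and both stereocentres of 7 go back to two achiral, acyclic components. The forward reaction needs a chiral Lewis acid to choose the enal face and must add to the C=C bond and not to the C=O bond.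

**C5=C10 bond.** Enal 4 is cut at its alkene into pent-4-ynal 2 and the formyl-stabilised ylide 3. Aldehyde 2 comes from pent-4-yn-1-ol 1 by oxidation. Only E selectivity is required, which a stabilised ylide provides.

## Roads not taken

**Alternative 1: three-component coupling on a ring B enone.**
- Cut: the C9–C11 and C10–CH3 bonds, leading back to the cyclohexenone A1, whose side chain is a ketal-masked 3-oxobutyl group.
- Forward key step: a silylmethyl copper reagent (a masked hydroxymethyl anion) adds to C9 anti to the C8 silyloxy group, and the enolate is trapped at C10 by a methyl electrophile to give A2. No ring is formed.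
- Merits: the trans relation of the C9 arm and the C10 methyl is set in one flask by substrate control. Absolute configuration comes from a single oxygenated centre.
- Weak points: alkylation of a fully substituted enolate next to a new β-substituent is slow and prone to proton transfer. Ring A still has to be made by ketal hydrolysis and aldol condensation. That leaves the unsaturation at C4=C5, so deconjugative dimethylation, a stereoselective reduction to set C5, introduction of C1=C2, conversion of the C8 oxygen into the methylene, oxidation of the C–Si bond and the etherification all follow.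
- Comparison: its C9/C10 control is more certain than the indium step of the chosen plan. Against that, the chosen plan delivers ring A at the correct oxidation level directly from the cycloaddition, sets C5 and C10 together, and needs roughly half the number of steps.

**Alternative 2: radical bicyclisation of an epoxy-farnesyl aryl ether.**
- Cut: C4–C5 and C9–C10, opening both rings to the 2Z,6E-epoxypolyene ether A3, which already carries the coumarin.
- Forward key step: a titanocene chloride reductant (Cp2TiCl, trivalent titanium) opens the epoxide and the radical cascade closes rings A and B, ending as the C8=C12 methylene. The product A4 is the 1,2-dihydro-3-hydroxy analogue of 15. Oxidation of the alcohol and dehydrogenation at C1–C2 would finish the synthesis.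
- Merits: it is the shortest route on paper and is biomimetic. The Z alkene encodes the axial C9 arm. The ether is made on an unhindered allylic carbon, so the hindered etherification of the chosen plan is avoided.
- Weak points: A3 needs the less accessible 2Z chain and an enantioselective terminal epoxidation. Cascades of this kind usually give moderate material throughput with monocyclic and alkene-isomeric by-products. The coumarin C3=C4 bond is exposed to radicals and a low-valent metal. The end game must dehydrogenate a ketone next to that coumarin and the exocyclic alkene.
- Comparison: it is better in step count. The chosen plan offers a catalytic asymmetric step of a well-understood type, one ring per step, introduction of the costly phenol 14 last, and no late dehydrogenation.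

**Alternative 3: squarate benzannulation to build the arene on the terpene.**
- Cut: the benzene ring of the coumarin at C8a′–C4a′, back to the 4-alkenyl-4-methoxycyclobutenone A5 that bears the terpene as an alkoxy group.
- Forward key step: thermolysis opens A5 to a dienylketene, which closes by six-electron electrocyclisation and tautomerises to the phenol A6. Acetal hydrolysis, olefination and lactonisation would then form the pyranone.
- Merits: the C11–O bond is made by addition–elimination on a four-membered dione, not by substitution with a di-ortho-substituted phenol. The hexasubstituted arene is regiodefined and easily varied.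
- Weak points: it does not address the terpene, which is needed complete, and with C3 protected as a silyl ether because organolithium and thermal steps follow. The carbonyl addition that makes A5 must distinguish two nearly equivalent carbonyl groups. Several steps are spent rebuilding a phenol that can be bought as 14. The enone must be regenerated at the end.
- Comparison: its only advantage is avoiding the hindered etherification. The chosen plan accepts that risk and has a sulfonate displacement in reserve.

Key step: step 3

## Route

Remark: the C9 carbinol centre of 8, 9, 10 and 11 is expected as an epimer mixture and is left undefined, because step 7 turns C9 into an sp2 carbon; isofraxidin 14 is taken as a purchasable natural phenol.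

Step 1
Reactants: 1 pent-4-yn-1-ol
Product: 2 pent-4-ynal
Conditions: TEMPO (10 mol %), PhI(OAc)2 (1.1 equiv), CH2Cl2, rt; solution used directly
Reagents that add atoms: none
Why: Oxoammonium (TEMPO) oxidation of a primary alcohol stops at the aldehyde and leaves the terminal alkyne untouched; the volatile aldehyde is carried on in solution.

Step 2
Reactants: 2 pent-4-ynal; 3 2-(triphenylphosphoranylidene)propanal
Product: 4 (E)-2-methylhept-2-en-6-ynal
Conditions: PhMe, 80 °C
Reagents that add atoms: none
Why: Wittig olefination with a formyl-stabilised ylide is under thermodynamic control in its addition step and should give the E trisubstituted enal; the α-branched product is too hindered to react on with a second ylide at a useful rate.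

Step 3
Reactants: 4 (E)-2-methylhept-2-en-6-ynal; 5 Danishefsky's diene, (E)-1-methoxy-3-(trimethylsilyloxy)buta-1,3-diene
Product: 7 (1S,6R)-6-(but-3-ynyl)-1-methyl-4-oxocyclohex-2-ene-1-carbaldehyde, via silyl enol ether cycloadduct 6 (not isolated)
Conditions: (S)-1-(2-methylphenyl)-3,3-diphenyltetrahydro-1H,3H-pyrrolo[1,2-c][1,3,2]oxazaborole (20 mol %), (CF3SO2)2NH (18 mol %), 5 (2 equiv), CH2Cl2, −78 → −40 °C; then 1 M HCl, THF, 0 °C
Reagents that add atoms: none
Why: The N-protonated oxazaborolidine is a cationic boron Lewis acid that binds the formyl oxygen of 4 syn to the formyl hydrogen, with the formyl C–H held against the ring oxygen, so the s-trans enal lies over one phenyl group and only its C10-Re/C5-Si face is open. Diene 5 adds to that face in a concerted, asynchronous [4+2] cycloaddition in which its nucleophilic CH2 terminus (future C4) bonds first to the β-carbon C5 and its methoxy-bearing terminus (future C1) to the α-carbon C10, so matched polarity fixes the regiochemistry. Ring A is closed by this cycloaddition, both σ-bonds forming suprafacially on each partner; the closest known reaction type is the oxazaborolidinium-catalysed Diels–Alder reaction of α-substituted acroleins with siloxy dienes. C10 is set by the catalyst-controlled choice of enal face, and C5 follows from C10 because suprafacial addition to the E alkene places C6 and the formyl carbon C9 trans whatever the endo/exo ratio; the methoxy-bearing centre of 6 is formed as a mixture and is erased. Aqueous acid then hydrolyses the enol silane of 6 and expels methanol in an E1cB-type elimination, releasing the C1=C2–C3=O enone of 7, neither of whose stereocentres is enolisable. The step needs enantiofacial selectivity, which the catalyst supplies, and preference for the C=C over the C=O bond, which is supported by α-branching at the formyl group and by keeping the triflimide below the oxazaborolidine so that no free Brønsted acid degrades the diene.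

Step 4
Reactants: 7 (1S,6R)-6-(but-3-ynyl)-1-methyl-4-oxocyclohex-2-ene-1-carbaldehyde
Product: 8 4a-methyl-6-methylidene-5-(triethylsilyloxy)-4a,5,6,7,8,8a-hexahydronaphthalen-2(1H)-one (trans-fused, ring-fusion configuration carried over from 7, C5 epimers)
Conditions: Ni(cod)2 (10 mol %), PBu3 (20 mol %), Et3SiH (5 equiv), THF, 0 °C → rt, slow addition of 7
Reagents that add atoms: triethylsilane, CC[SiH](CC)CC
Why: Nickel-catalysed reductive cyclisation of an ynal with a silane: zerovalent nickel couples the formyl carbon C9 and the internal alkyne carbon C8 by oxidative cyclisation to an oxanickelacyclopentene, Et3SiH cleaves the Ni–O bond by σ-bond metathesis, and C–H reductive elimination leaves the C8=C12 methylene and the C9 silyl ether. The six-membered ring closes onto the preset trans C5/C10 pair, so the trans-decalin is fixed, and the enone should stay out because coupling at C1 would need a bridged bicyclo[3.3.1] metallacycle with the side chain axial.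

Step 5
Reactants: 8 4a-methyl-6-methylidene-5-(triethylsilyloxy)-4a,5,6,7,8,8a-hexahydronaphthalen-2(1H)-one
Product: 10 1,1,4a-trimethyl-6-methylidene-5-(triethylsilyloxy)-4a,5,6,7,8,8a-hexahydronaphthalen-2(1H)-one, via 4-monomethyl ketone 9 (not isolated)
Conditions: t-BuOK (3 equiv), MeI (6 equiv), THF, −20 → 0 °C
Reagents that add atoms: iodomethane, CI
Why: Exhaustive α-alkylation of a ketone enolate: C4 (drimane numbering) is the only carbon of 8 with enolisable hydrogens, since C2 is vinylic and C10 quaternary, so the cross-conjugated potassium dienolate is methylated twice at C4 without regiochemical doubt. The neopentylic β-carbon C1 suppresses Michael self-condensation, and the silyl ether keeps the C9 oxygen from being methylated.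

Step 6
Reactants: 10 1,1,4a-trimethyl-6-methylidene-5-(triethylsilyloxy)-4a,5,6,7,8,8a-hexahydronaphthalen-2(1H)-one
Product: 11 5-hydroxy-1,1,4a-trimethyl-6-methylidene-4a,5,6,7,8,8a-hexahydronaphthalen-2(1H)-one (C5 epimers)
Conditions: HF·pyridine, pyridine, THF, 0 °C → rt
Reagents that add atoms: none
Why: Fluoride-driven Si–O cleavage under buffered conditions that neither isomerise the exocyclic alkene nor touch the enone.

Step 7
Reactants: 11 5-hydroxy-1,1,4a-trimethyl-6-methylidene-4a,5,6,7,8,8a-hexahydronaphthalen-2(1H)-one
Product: 12 6-(bromomethyl)-1,1,4a-trimethyl-4a,7,8,8a-tetrahydronaphthalen-2(1H)-one (the C12 bromide with the C8=C9 alkene)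
Conditions: PBr3 (0.4 equiv), pyridine (cat.), Et2O, −10 → 0 °C; used without storage
Reagents that add atoms: phosphorus tribromide, BrP(Br)Br
Why: Bromination with allylic transposition (SN2′): the phosphite ester at the secondary, neopentylic C9 cannot be displaced directly, so bromide enters at the unhindered methylene C12 and the alkene moves to C8=C9, which is also the thermodynamically preferred primary allylic bromide. Both C9 epimers of 11 converge and the C9 centre is erased on purpose.

Step 8
Reactants: 12 6-(bromomethyl)-1,1,4a-trimethyl-4a,7,8,8a-tetrahydronaphthalen-2(1H)-one
Product: 13 (4aR,5S,8aS)-5-(hydroxymethyl)-1,1,4a-trimethyl-6-methylidene-4a,5,6,7,8,8a-hexahydronaphthalen-2(1H)-one (drimane numbering 5S,9S,10R)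
Conditions: In powder (2 equiv), 37 % aq. HCHO (10 equiv), THF–H2O (1:1), rt
Reagents that add atoms: formaldehyde, C=O
Why: Barbier-type indium-mediated allylation of formaldehyde in water: the allylindium formed at C12 reacts through a cyclic six-membered transition state at its γ-carbon C9, forming C9–C11 and returning the alkene to C8=C12. Formaldehyde is delivered to the face of C9 opposite the axial C10 methyl (axial attack on the half-chair), which places the C11 arm trans to that methyl as in the target. The C3 ketone, shielded by the C4 gem-dimethyl group, should not compete with formaldehyde.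

Step 9
Reactants: 13 (4aR,5S,8aS)-5-(hydroxymethyl)-1,1,4a-trimethyl-6-methylidene-4a,5,6,7,8,8a-hexahydronaphthalen-2(1H)-one; 14 isofraxidin (7-hydroxy-6,8-dimethoxy-2H-chromen-2-one)
Product: 15 7-{[(1S,4aS,8aR)-5,5,8a-trimethyl-2-methylidene-6-oxo-1,2,3,4,4a,5,6,8a-octahydronaphthalen-1-yl]methoxy}-6,8-dimethoxy-2H-chromen-2-one (target)
Conditions: PPh3, DIAD, THF, 0 °C → rt
Reagents that add atoms: none
Why: Mitsunobu etherification: the phosphonium-activated primary alcohol is displaced at the non-stereogenic C11 by the acidic, coumarin-conjugated phenoxide of 14 under neutral conditions that spare the lactone, the enone and the exocyclic alkene.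

## Compound list

1 | pent-4-yn-1-ol | C#CCCCO | starting material
2 | pent-4-ynal | C#CCCC=O | intermediate
3 | 2-(triphenylphosphoranylidene)propanal | CC(C=O)=P(c1ccccc1)(c1ccccc1)c1ccccc1 | starting material
4 | (E)-2-methylhept-2-en-6-ynal | C#CCC/C=C(\C)C=O | intermediate
5 | Danishefsky's diene, (E)-1-methoxy-3-(trimethylsilyloxy)buta-1,3-diene | CO/C=C/C(=C)O[Si](C)(C)C | starting material
6 | (1S,6R)-6-(but-3-ynyl)-2-methoxy-1-methyl-4-(trimethylsilyloxy)cyclohex-3-ene-1-carbaldehyde (C2 epimers) | C#CCC[C@@H]1CC(O[Si](C)(C)C)=CC(OC)[C@@]1(C)C=O | intermediate (not isolated)
7 | (1S,6R)-6-(but-3-ynyl)-1-methyl-4-oxocyclohex-2-ene-1-carbaldehyde | C#CCC[C@@H]1CC(=O)C=C[C@@]1(C)C=O | intermediate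
8 | 4a-methyl-6-methylidene-5-(triethylsilyloxy)-4a,5,6,7,8,8a-hexahydronaphthalen-2(1H)-one (trans-fused, C5 epimers) | C=C1CC[C@@H]2CC(=O)C=C[C@@]2(C)C1O[Si](CC)(CC)CC | intermediate
9 | 1,4a-dimethyl-6-methylidene-5-(triethylsilyloxy)-4a,5,6,7,8,8a-hexahydronaphthalen-2(1H)-one (trans-fused, C1 and C5 epimers) | C=C1CC[C@@H]2C(C)C(=O)C=C[C@@]2(C)C1O[Si](CC)(CC)CC | intermediate (not isolated)
10 | 1,1,4a-trimethyl-6-methylidene-5-(triethylsilyloxy)-4a,5,6,7,8,8a-hexahydronaphthalen-2(1H)-one (trans-fused, C5 epimers) | C=C1CC[C@@H]2C(C)(C)C(=O)C=C[C@@]2(C)C1O[Si](CC)(CC)CC | intermediate
11 | 5-hydroxy-1,1,4a-trimethyl-6-methylidene-4a,5,6,7,8,8a-hexahydronaphthalen-2(1H)-one (trans-fused, C5 epimers) | C=C1CC[C@@H]2C(C)(C)C(=O)C=C[C@@]2(C)C1O | intermediate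
12 | 6-(bromomethyl)-1,1,4a-trimethyl-4a,7,8,8a-tetrahydronaphthalen-2(1H)-one (trans-fused) | BrCC1=C[C@]2(C)C=CC(=O)C(C)(C)[C@H]2CC1 | intermediate
13 | (4aR,5S,8aS)-5-(hydroxymethyl)-1,1,4a-trimethyl-6-methylidene-4a,5,6,7,8,8a-hexahydronaphthalen-2(1H)-one | C=C1CC[C@@H]2C(C)(C)C(=O)C=C[C@@]2(C)[C@H]1CO | intermediate
14 | isofraxidin, 7-hydroxy-6,8-dimethoxy-2H-chromen-2-one | COc1cc2ccc(=O)oc2c(OC)c1O | starting material
15 | 7-{[(1S,4aS,8aR)-5,5,8a-trimethyl-2-methylidene-6-oxo-1,2,3,4,4a,5,6,8a-octahydronaphthalen-1-yl]methoxy}-6,8-dimethoxy-2H-chromen-2-one (CNP0227866.1) | C=C1CC[C@@H]2C(C)(C)C(=O)C=C[C@@]2(C)[C@H]1COc1c(OC)cc2ccc(=O)oc2c1OC | target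

## Step count and risk

Total step count: 9. Longest linear sequence: 9 steps (1 → 15); compounds 3, 5 and 14 enter as purchased materials.

**Step 3 (key step).**
- What may go wrong: the very nucleophilic diene may attack the activated formyl carbon (aldol-type or hetero-Diels–Alder pathway) in place of the C=C bond. The strongly acidic catalyst may desilylate or oligomerise the diene. The β-substituent lowers dienophile reactivity, so a slow reaction with eroded facial selectivity is possible.
- If only the sense of induction is opposite to the model, the (R)-oxazaborolidine is used.
- Fallback, from 4 back to 7: enal 4 is combined with 1-(dimethylamino)-3-(tert-butyldimethylsilyloxy)buta-1,3-diene under a neutral chiral salen complex, N,N′-bis(3,5-di-tert-butylsalicylidene)cyclohexane-1,2-diaminochromium chloride (trivalent chromium), using the ligand enantiomer that gives the (1S,6R) series. The more reactive diene allows a much weaker Lewis acid. The amino siloxy cycloadduct F1 is then treated with dilute aqueous HCl in THF, which hydrolyses the enol silane and eliminates dimethylamine, and the route is rejoined at 7.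

**Step 4.**
- What may go wrong: nickel may engage the enone, either by coupling the alkyne with the β-carbon C1 or by being held as an enone complex. The terminal alkyne may oligomerise.
- Fallback, from 6 back to 8: the cycloaddition mixture of step 3 is quenched with triethylamine and filtered without aqueous acid, so that 6 is obtained with its enone still masked. The same Ni(cod)2/PBu3/Et3SiH cyclisation then gives the bicyclic enol silane F2, in which no enone is present during the nickel step. Mild acid (pyridinium p-toluenesulfonate in wet THF, followed by DBU if loss of methanol is incomplete) unveils the enone while the hindered triethylsilyl ether persists, and the route is rejoined at 8.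

**Step 8.**
- What may go wrong: bond formation may occur through the primary carbon C12 because C9 is neopentylic. Facial selectivity at C9 may be incomplete. The allyl halide may dimerise reductively.
- Fallback, from 12 back to 13: bromide 12 is silylated with Me3SiSiMe3 and Pd2(dba)3 (zerovalent palladium) in DMF to the primary allylsilane F3. Hydroxymethylation of F3 with paraformaldehyde and Me2AlCl in CH2Cl2 at −78 °C (Hosomi–Sakurai type, open transition state) forces bond formation at the carbon γ to silicon, which is C9, again on the face opposite the angular methyl, and gives 13.

**Step 9.**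
- What may go wrong: displacement at the β-branched, axial C11 by a phenol flanked by two methoxy groups may be slow. That would leave room for elimination toward the conjugated diene or alkylation of the reduced azodicarboxylate.
- Fallback, from 13 back to 15: alcohol 13 is converted with MsCl and Et3N in CH2Cl2 at 0 °C into the mesylate F4. F4 is displaced by the caesium phenoxide of 14 (Cs2CO3, DMF, 60 °C) in a Williamson-type substitution to give 15.

## Further compounds

F1 | step 3 | (1S,6R)-6-(but-3-ynyl)-4-(tert-butyldimethylsilyloxy)-2-(dimethylamino)-1-methylcyclohex-3-ene-1-carbaldehyde (C2 epimers) | C#CCC[C@@H]1CC(O[Si](C)(C)C(C)(C)C)=CC(N(C)C)[C@@]1(C)C=O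
F2 | step 4 | 4-methoxy-4a-methyl-6-methylidene-5-(triethylsilyloxy)-2-(trimethylsilyloxy)-1,4,4a,5,6,7,8,8a-octahydronaphthalene (trans-fused, C4 and C5 epimers) | C=C1CC[C@@H]2CC(O[Si](C)(C)C)=CC(OC)[C@@]2(C)C1O[Si](CC)(CC)CC
F3 | step 8 | 1,1,4a-trimethyl-6-[(trimethylsilyl)methyl]-4a,7,8,8a-tetrahydronaphthalen-2(1H)-one (trans-fused) | C[Si](C)(C)CC1=C[C@]2(C)C=CC(=O)C(C)(C)[C@H]2CC1
F4 | step 9 | [(1S,4aS,8aR)-5,5,8a-trimethyl-2-methylidene-6-oxo-1,2,3,4,4a,5,6,8a-octahydronaphthalen-1-yl]methyl methanesulfonate | C=C1CC[C@@H]2C(C)(C)C(=O)C=C[C@@]2(C)[C@H]1COS(C)(=O)=O
A1 | alternative 1 | 4-(tert-butyldimethylsilyloxy)-2-[2-(2-methyl-1,3-dioxolan-2-yl)ethyl]cyclohex-2-en-1-one | CC1(CCC2=C[C@H](O[Si](C)(C)C(C)(C)C)CCC2=O)OCCO1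
A2 | alternative 1 | 4-(tert-butyldimethylsilyloxy)-3-{[dimethyl(propan-2-yloxy)silyl]methyl}-2-methyl-2-[2-(2-methyl-1,3-dioxolan-2-yl)ethyl]cyclohexan-1-one | CC1(CC[C@@]2(C)[C@@H](C[Si](C)(C)OC(C)C)[C@H](O[Si](C)(C)C(C)(C)C)CCC2=O)OCCO1
A3 | alternative 2 | 7-{[(2Z,6E)-9-(3,3-dimethyloxiran-2-yl)-3,7-dimethylnona-2,6-dien-1-yl]oxy}-6,8-dimethoxy-2H-chromen-2-one | CC1(C)O[C@@H]1CC/C(C)=C/CC/C(C)=C\COc1c(OC)cc2ccc(=O)oc2c1OC
A4 | alternative 2 | 7-{[6-hydroxy-5,5,8a-trimethyl-2-methylidenedecahydronaphthalen-1-yl]methoxy}-6,8-dimethoxy-2H-chromen-2-one (1,2-dihydro-3-hydroxy analogue of 15) | C=C1CC[C@@H]2C(C)(C)[C@H](O)CC[C@@]2(C)[C@H]1COc1c(OC)cc2ccc(=O)oc2c1OC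
A5 | alternative 3 | 3-{[6-(tert-butyldimethylsilyloxy)-5,5,8a-trimethyl-2-methylidenedecahydronaphthalen-1-yl]methoxy}-4-[(E)-3,3-diethoxyprop-1-en-1-yl]-2,4-dimethoxycyclobut-2-en-1-one | C=C1CC[C@@H]2C(C)(C)[C@H](O[Si](C)(C)C(C)(C)C)CC[C@@]2(C)[C@H]1COC3=C(OC)C(=O)C3(OC)/C=C/C(OCC)OCC
A6 | alternative 3 | 4-{[6-(tert-butyldimethylsilyloxy)-5,5,8a-trimethyl-2-methylidenedecahydronaphthalen-1-yl]methoxy}-2-hydroxy-3,5-dimethoxybenzaldehyde diethyl acetal | C=C1CC[C@@H]2C(C)(C)[C@H](O[Si](C)(C)C(C)(C)C)CC[C@@]2(C)[C@H]1COc1c(OC)cc(C(OCC)OCC)c(O)c1OC
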